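The (Z)-γ-alkylidenebutenolide (ring atoms O1, C2(=O), C3, C4, C5 and the exocyclic methine) lies between the epoxycyclohexane ring and the polyenyne chain, and the route rests on opening it at C4–C5 and O1–C5. One Pd/Cu operation couples a terminal alkyne with a (Z)-β-iodoacrylic acid and lets the cis carboxylate close the lactone onto the new alkyne. This sets the Z exocyclic alkene and releases the unprotected target. The precursors are the ring-A C23 tetraenediyne with a free terminal alkyne and the epoxy dienoic acid with iodine cis to CO2H. Both rings derive from one actinol-based enol triflate, and all four stereocentres are in place beforehand.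

Key step: step 23

Remark: metalated transients (enolates, acetylides, phosphonate anions, organochromium species) are not numbered; only covalent intermediates that could in principle be isolated are. All polyene compounds (from 8 and 12 onward) are handled under argon in dim light.

Step 1
Reactants: 1 ketoisophorone
Product: 2 (6R)-2,2,6-trimethylcyclohexane-1,4-dione [(R)-levodione]
Conditions: ene-reductase (old-yellow-enzyme type), NADP+ (cat.), glucose dehydrogenase, D-glucose, phosphate buffer pH 7, 30 °C
Reagents that add atoms: none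
Why: Biocatalytic asymmetric conjugate reduction of the enedione C=C should set the 6R methyl-bearing centre under enzyme control.

Step 2
Reactants: 2 (R)-levodione
Product: 3 (4R,6R)-4-hydroxy-2,2,6-trimethylcyclohexanone [(4R,6R)-actinol, OH trans to the 6-methyl]
Conditions: H2, Raney Ni (neutral), MeOH, rt; trans isomer purified by crystallisation
Reagents that add atoms: none
Why: Chemoselective heterogeneous hydrogenation of the unhindered C4 carbonyl (C1 is flanked by a quaternary and a tertiary carbon) should add hydrogen from the equatorial side, away from the axial C2 methyl, so the 4R carbinol forms under substrate control by C6.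

Step 3
Reactants: 3 (4R,6R)-actinol
Product: 4 (4R,6R)-4-[(tert-butyldimethylsilyl)oxy]-2,2,6-trimethylcyclohexanone
Conditions: TBSCl, imidazole, DMF, rt
Reagents that add atoms: tert-butyldimethylsilyl chloride, CC(C)(C)[Si](C)(C)Cl
Why: Standard silylation of a secondary alcohol; the TBS ether should survive the amide base, palladium, hydride, titanium and chromium steps that follow.

Step 4
Reactants: 4 TBS-actinol
Product: 5 (4R)-4-[(tert-butyldimethylsilyl)oxy]-2,6,6-trimethylcyclohex-1-en-1-yl trifluoromethanesulfonate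
Conditions: LDA, THF, −78 to 0 °C; PhNTf2, −78 °C to rt
Reagents that add atoms: N-phenylbis(trifluoromethanesulfonimide), O=S(=O)(N(c1ccccc1)S(=O)(=O)C(F)(F)F)C(F)(F)F
Why: Enolate O-triflation; C6 carries the only α-hydrogen, so a single tetrasubstituted enol triflate should form, which erases C6 and leaves the C4 centre untouched.

Step 5
Reactants: 5 enol triflate; 6 (E)-3-methylpent-2-en-4-yn-1-ol
Product: 7 (2E)-5-[(4R)-4-(TBS-oxy)-2,6,6-trimethylcyclohex-1-en-1-yl]-3-methylpent-2-en-4-yn-1-ol
Conditions: Pd(PPh3)4 (5 mol %), CuI (10 mol %), Et3N, DMF, 50 °C, degassed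
Reagents that add atoms: none
Why: Sonogashira coupling of a vinyl triflate with a terminal alkyne; the free primary allylic alcohol is tolerated and the E trisubstituted alkene of 6 is carried over unchanged.

Step 6
Reactants: 7 C15 enynol
Product: 8 (2E)-5-[(4R)-4-(TBS-oxy)-2,6,6-trimethylcyclohex-1-en-1-yl]-3-methylpent-2-en-4-ynal
Conditions: activated MnO2, CH2Cl2, rt
Reagents that add atoms: none
Why: Mild allylic oxidation with manganese dioxide should stop at the enal without touching the silyl ether or the enyne.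

Step 7
Reactants: 8 C15 enynal
Product: 9 tert-butyl{[(1R)-4-[(3E,5E)-6-iodo-3-methylhexa-3,5-dien-1-yn-1-yl]-3,5,5-trimethylcyclohex-3-en-1-yl]oxy}dimethylsilane
Conditions: CrCl2, CHI3, THF–dioxane, 0 °C to rt, dark
Reagents that add atoms: iodoform, IC(I)I
Why: Takai iodo-olefination; the gem-dichromium reagent should convert the aldehyde into the (E)-vinyl iodide, and the aprotic, non-basic medium leaves the neighbouring trisubstituted alkene geometry alone.

Step 8
Reactants: 6 (E)-3-methylpent-2-en-4-yn-1-ol
Product: 11 (2E)-3-methyl-5-(trimethylsilyl)pent-2-en-4-yn-1-ol, via bis-silylated enynol 10 (not isolated)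
Conditions: n-BuLi (2.2 equiv), THF, −78 °C; TMSCl (2.3 equiv), −78 °C to rt; then 1 M HCl, THF, 0 °C
Reagents that add atoms: chlorotrimethylsilane, C[Si](C)(C)Cl
Why: Silylation of the alkoxide/acetylide dianion followed by selective acidic cleavage of the labile O–Si bond should leave the C-silyl alkyne, which masks the alkyne C–H through the chromium and palladium steps.

Step 9
Reactants: 11 TMS-enynol
Product: 12 (2E)-3-methyl-5-(trimethylsilyl)pent-2-en-4-ynal
Conditions: activated MnO2, CH2Cl2, rt
Reagents that add atoms: none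
Why: Allylic oxidation with manganese dioxide; the silyl group also makes this small enal less volatile.

Step 10
Reactants: 12 TMS-enynal
Product: 13 trimethyl[(3E,5E)-3-methyl-6-(4,4,5,5-tetramethyl-1,3,2-dioxaborolan-2-yl)hexa-3,5-dien-1-yn-1-yl]silane
Conditions: Cl2CHB(pin), CrCl2, LiI, THF, rt, dark
Reagents that add atoms: 2-(dichloromethyl)-4,4,5,5-tetramethyl-1,3,2-dioxaborolane, ClC(Cl)B1OC(C)(C)C(C)(C)O1
Why: Takai–Utimoto boryl-olefination should turn the aldehyde into the (E)-alkenyl pinacol boronate by the same gem-dichromium mechanism as in step 7.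

Step 11
Reactants: 9 dienyl iodide; 13 dienyl boronate
Product: 14 tert-butyldimethyl{[(1R)-3,5,5-trimethyl-4-[(3E,5E,7E,9E)-3,10-dimethyl-12-(trimethylsilyl)dodeca-3,5,7,9-tetraene-1,11-diyn-1-yl]cyclohex-3-en-1-yl]oxy}silane
Conditions: Pd(dppf)Cl2 (5 mol %), K3PO4 (3 M aq), THF, 40 °C, degassed, dark
Reagents that add atoms: none
Why: Suzuki–Miyaura coupling joins the two sp2 carbons with retention of both alkene geometries, so the central diene is formed without any allylic carbanion that could scramble the alkyne-flanked trisubstituted alkenes; the C-silyl group prevents alkynylation of the iodide.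

Step 12
Reactants: 14 bis-silylated C23 polyenediyne
Product: 15 (1R)-4-[(3E,5E,7E,9E)-3,10-dimethyldodeca-3,5,7,9-tetraene-1,11-diyn-1-yl]-3,5,5-trimethylcyclohex-3-en-1-ol
Conditions: TBAF (3 equiv), THF, 0 °C to rt; used directly in step 23
Reagents that add atoms: none
Why: Fluoride-mediated desilylation should remove the O-TBS and the C-TMS group in one operation, so the sensitive terminal polyenyne is generated only immediately before the coupling.

Step 13
Reactants: 5 enol triflate
Product: 16 methyl (4R)-4-[(tert-butyldimethylsilyl)oxy]-2,6,6-trimethylcyclohex-1-ene-1-carboxylate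
Conditions: Pd(OAc)2 (5 mol %), PPh3, CO (1 atm), Et3N, MeOH–DMF, 60 °C
Reagents that add atoms: carbon monoxide, [C-]#[O+]; methanol, CO
Why: Palladium-catalysed methoxycarbonylation of a vinyl triflate (oxidative addition, CO insertion, methanolysis of the acyl-palladium) installs the one-carbon unit on the hindered ring carbon.

Step 14
Reactants: 16 enoate
Product: 17 [(4R)-4-[(tert-butyldimethylsilyl)oxy]-2,6,6-trimethylcyclohex-1-en-1-yl]methanol
Conditions: DIBAL-H (2.5 equiv), CH2Cl2, −78 to 0 °C; Rochelle salt work-up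
Reagents that add atoms: none
Why: DIBAL-H 1,2-reduction of the conjugated ester should give the allylic alcohol needed to direct the epoxidation.

Step 15
Reactants: 17 allylic alcohol
Product: 18 [(1R,4S,6R)-4-[(tert-butyldimethylsilyl)oxy]-2,2,6-trimethyl-7-oxabicyclo[4.1.0]heptan-1-yl]methanol (epoxide anti to the silyloxy group)
Conditions: Ti(OiPr)4, D-(−)-diethyl tartrate, t-BuOOH (anhydrous), 4 Å MS, CH2Cl2, −20 °C
Reagents that add atoms: tert-butyl hydroperoxide, CC(C)(C)OO
Why: Sharpless asymmetric epoxidation; the titanium–D-(−)-tartrate complex bound to the allylic hydroxyl should deliver oxygen to the alkene face opposite the C4 silyloxy group, setting both epoxide carbons (1R,6R) under reagent control.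

Step 16
Reactants: 18 epoxy alcohol
Product: 19 (1S,4S,6R)-4-[(tert-butyldimethylsilyl)oxy]-2,2,6-trimethyl-7-oxabicyclo[4.1.0]heptane-1-carbaldehyde
Conditions: TPAP (5 mol %), NMO, 4 Å MS, CH2Cl2, rt
Reagents that add atoms: none
Why: Ley–Griffith oxidation under neutral conditions should give the aldehyde without opening the epoxide; the α-carbon is quaternary and cannot epimerise (the descriptor at C1 changes only through CIP priorities).

Step 17
Reactants: 20 methyl propiolate
Product: 21 methyl (2Z)-2-(hydroxymethyl)-3-iodoprop-2-enoate (iodine cis to the ester)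
Conditions: MgI2, monomeric CH2O (from cracked paraformaldehyde), CH2Cl2, −20 to 0 °C
Reagents that add atoms: formaldehyde, C=O; magnesium iodide, [Mg+2].[I-].[I-]
Why: Iodo-Morita–Baylis–Hillman (halo-aldol) reaction; conjugate addition of iodide gives a magnesium β-iodoallenolate that adds to formaldehyde at the α-carbon, and the chelated kinetic pathway should place iodine cis to the ester.

Step 18
Reactants: 21 iodo-MBH alcohol
Product: 22 methyl (2E)-2-(bromomethyl)-3-iodoprop-2-enoate (same geometry, iodine cis to the ester)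
Conditions: CBr4, PPh3, CH2Cl2, 0 °C
Reagents that add atoms: carbon tetrabromide, BrC(Br)(Br)Br
Why: Appel bromination of the primary allylic alcohol under neutral conditions keeps the vinyl iodide and the alkene geometry intact (the descriptor changes only because CH2Br outranks the ester).

Step 19
Reactants: 22 allylic bromide
Product: 23 methyl (2E)-2-[(diethoxyphosphoryl)methyl]-3-iodoprop-2-enoate (iodine cis to the ester)
Conditions: P(OEt)3 (1.5 equiv), toluene, 80–90 °C, EtBr distilled off
Reagents that add atoms: triethyl phosphite, CCOP(OCC)OCC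
Why: Michaelis–Arbuzov reaction; direct SN2 displacement at the activated primary allylic bromide should be much faster than attack at the hindered iodine-bearing vinylic carbon.

Step 20
Reactants: 23 phosphonate; 19 epoxy aldehyde
Product: 24 methyl (2Z)-3-iodo-2-{(E)-2-[(1S,4S,6R)-4-(TBS-oxy)-2,2,6-trimethyl-7-oxabicyclo[4.1.0]heptan-1-yl]ethenyl}prop-2-enoate
Conditions: LiHMDS (1.05 equiv), THF, −78 °C; then 19, −78 to 0 °C, dark
Reagents that add atoms: none
Why: Horner–Wadsworth–Emmons olefination of an allylic phosphonate anion with a non-enolisable aldehyde should give the E disubstituted alkene, while the iodoacrylate geometry and the three stereocentres are not involved.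

Step 21
Reactants: 24 silyl-protected iodo dienoate
Product: 25 methyl (2Z)-3-iodo-2-{(E)-2-[(1S,4S,6R)-4-hydroxy-2,2,6-trimethyl-7-oxabicyclo[4.1.0]heptan-1-yl]ethenyl}prop-2-enoate
Conditions: TBAF (1.5 equiv), THF, 0 °C to rt
Reagents that add atoms: none
Why: Fluoride cleavage of the secondary TBS ether under non-acidic conditions spares the vinyl epoxide and the vinyl iodide.

Step 22
Reactants: 25 hydroxy ester
Product: 26 (2Z)-3-iodo-2-{(E)-2-[(1S,4S,6R)-4-hydroxy-2,2,6-trimethyl-7-oxabicyclo[4.1.0]heptan-1-yl]ethenyl}prop-2-enoic acid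
Conditions: LiOH·H2O (3 equiv), THF–H2O, 0 °C to rt; then cold aq. citric acid to pH 4; used at once
Reagents that add atoms: lithium hydroxide (its oxygen ends in the carboxyl group), [Li+].[OH-]
Why: Saponification of the methyl ester by acyl substitution should outpace attack at the α-substituted β-iodo carbon, and buffered acidification with immediate use keeps the free acid from opening its own epoxide.

Step 23
Reactants: 15 ring-A C23 polyenediyne; 26 (Z)-β-iodo dienoic acid
Product: 28 the target (deacetylpyrrhoxanthin), via enynoic acid 27 (not isolated)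
Conditions: Pd(PPh3)4 (10 mol %), CuI (20 mol %), Et3N (4 equiv), degassed MeCN–THF, 25 °C, argon, dark; chromatography on Et3N-deactivated silica in dim light
Reagents that add atoms: none
Why: Pd(0) inserts into the vinylic C–I bond of 26 (present as its ammonium carboxylate), the copper acetylide of 15 transmetalates, and reductive elimination forms C4–C5 with retention to give the (Z)-2-en-4-ynoic acid 27, whose carboxylate sits cis to the new alkyne. π-Activation of that alkyne by Pd(II) or Cu(I) then triggers anti attack of the carboxylate oxygen on the proximal alkyne carbon and protodemetalation, which forms O1–C5. The closest known reaction type is the tandem Sonogashira coupling/lactonisation of (Z)-3-iodoalk-2-enoic acids with terminal alkynes to (Z)-γ-ylidenebutenolides. The butenolide ring closes in the 5-exo-dig mode; no stereocentre is created and the four existing ones are remote from the reacting atoms. The step needs 5-exo over 6-endo closure and Z geometry at the exocyclic alkene: the cis iodide/carboxyl arrangement fixed in 26 holds the oxygen over the proximal carbon, and anti oxymetalation places the polyene chain cis to O1. The amine-buffered, room-temperature medium should spare the epoxide, both free hydroxyls and the chromophore, so no further step follows.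

Compound list
1 | ketoisophorone (2,6,6-trimethylcyclohex-2-ene-1,4-dione) | CC1=CC(=O)CC(C)(C)C1=O | starting material
2 | (6R)-2,2,6-trimethylcyclohexane-1,4-dione | O=C1C(C)(C)CC(=O)C[C@H]1C | intermediate
3 | (4R,6R)-4-hydroxy-2,2,6-trimethylcyclohexanone | O=C1C(C)(C)C[C@H](O)C[C@H]1C | intermediate
4 | (4R,6R)-4-[(tert-butyldimethylsilyl)oxy]-2,2,6-trimethylcyclohexanone | O=C1C(C)(C)C[C@H](O[Si](C)(C)C(C)(C)C)C[C@H]1C | intermediate
5 | (4R)-4-[(tert-butyldimethylsilyl)oxy]-2,6,6-trimethylcyclohex-1-en-1-yl trifluoromethanesulfonate | CC1=C(OS(=O)(=O)C(F)(F)F)C(C)(C)C[C@H](O[Si](C)(C)C(C)(C)C)C1 | intermediate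
6 | (E)-3-methylpent-2-en-4-yn-1-ol | C#C/C(C)=C/CO | starting material
7 | (2E)-5-[(4R)-4-[(tert-butyldimethylsilyl)oxy]-2,6,6-trimethylcyclohex-1-en-1-yl]-3-methylpent-2-en-4-yn-1-ol | CC1=C(C#C/C(C)=C/CO)C(C)(C)C[C@H](O[Si](C)(C)C(C)(C)C)C1 | intermediate
8 | (2E)-5-[(4R)-4-[(tert-butyldimethylsilyl)oxy]-2,6,6-trimethylcyclohex-1-en-1-yl]-3-methylpent-2-en-4-ynal | CC1=C(C#C/C(C)=C/C=O)C(C)(C)C[C@H](O[Si](C)(C)C(C)(C)C)C1 | intermediate
9 | tert-butyl{[(1R)-4-[(3E,5E)-6-iodo-3-methylhexa-3,5-dien-1-yn-1-yl]-3,5,5-trimethylcyclohex-3-en-1-yl]oxy}dimethylsilane | CC1=C(C#C/C(C)=C/C=C/I)C(C)(C)C[C@H](O[Si](C)(C)C(C)(C)C)C1 | intermediate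
10 | trimethyl{[(2E)-3-methyl-5-(trimethylsilyl)pent-2-en-4-yn-1-yl]oxy}silane | C[Si](C)(C)C#C/C(C)=C/CO[Si](C)(C)C | intermediate
11 | (2E)-3-methyl-5-(trimethylsilyl)pent-2-en-4-yn-1-ol | C[Si](C)(C)C#C/C(C)=C/CO | intermediate
12 | (2E)-3-methyl-5-(trimethylsilyl)pent-2-en-4-ynal | C[Si](C)(C)C#C/C(C)=C/C=O | intermediate
13 | trimethyl[(3E,5E)-3-methyl-6-(4,4,5,5-tetramethyl-1,3,2-dioxaborolan-2-yl)hexa-3,5-dien-1-yn-1-yl]silane | C[Si](C)(C)C#C/C(C)=C/C=C/B1OC(C)(C)C(C)(C)O1 | intermediate
14 | tert-butyldimethyl{[(1R)-3,5,5-trimethyl-4-[(3E,5E,7E,9E)-3,10-dimethyl-12-(trimethylsilyl)dodeca-3,5,7,9-tetraene-1,11-diyn-1-yl]cyclohex-3-en-1-yl]oxy}silane | CC1=C(C#C/C(C)=C/C=C/C=C/C=C(C)/C#C[Si](C)(C)C)C(C)(C)C[C@H](O[Si](C)(C)C(C)(C)C)C1 | intermediate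
15 | (1R)-4-[(3E,5E,7E,9E)-3,10-dimethyldodeca-3,5,7,9-tetraene-1,11-diyn-1-yl]-3,5,5-trimethylcyclohex-3-en-1-ol | CC1=C(C#C/C(C)=C/C=C/C=C/C=C(C)/C#C)C(C)(C)C[C@H](O)C1 | intermediate
16 | methyl (4R)-4-[(tert-butyldimethylsilyl)oxy]-2,6,6-trimethylcyclohex-1-ene-1-carboxylate | CC1=C(C(=O)OC)C(C)(C)C[C@H](O[Si](C)(C)C(C)(C)C)C1 | intermediate
17 | [(4R)-4-[(tert-butyldimethylsilyl)oxy]-2,6,6-trimethylcyclohex-1-en-1-yl]methanol | CC1=C(CO)C(C)(C)C[C@H](O[Si](C)(C)C(C)(C)C)C1 | intermediate
18 | [(1R,4S,6R)-4-[(tert-butyldimethylsilyl)oxy]-2,2,6-trimethyl-7-oxabicyclo[4.1.0]heptan-1-yl]methanol | OC[C@@]12O[C@]1(C)C[C@@H](O[Si](C)(C)C(C)(C)C)CC2(C)C | intermediate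
19 | (1S,4S,6R)-4-[(tert-butyldimethylsilyl)oxy]-2,2,6-trimethyl-7-oxabicyclo[4.1.0]heptane-1-carbaldehyde | O=C[C@@]12O[C@]1(C)C[C@@H](O[Si](C)(C)C(C)(C)C)CC2(C)C | intermediate
20 | methyl propiolate | C#CC(=O)OC | starting material
21 | methyl (2Z)-2-(hydroxymethyl)-3-iodoprop-2-enoate | I/C=C(/CO)C(=O)OC | intermediate
22 | methyl (2E)-2-(bromomethyl)-3-iodoprop-2-enoate | I/C=C(/CBr)C(=O)OC | intermediate
23 | methyl (2E)-2-[(diethoxyphosphoryl)methyl]-3-iodoprop-2-enoate | I/C=C(/CP(=O)(OCC)OCC)C(=O)OC | intermediate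
24 | methyl (2Z)-3-iodo-2-{(E)-2-[(1S,4S,6R)-4-[(tert-butyldimethylsilyl)oxy]-2,2,6-trimethyl-7-oxabicyclo[4.1.0]heptan-1-yl]ethenyl}prop-2-enoate | I/C=C(/C=C/[C@@]12O[C@]1(C)C[C@@H](O[Si](C)(C)C(C)(C)C)CC2(C)C)C(=O)OC | intermediate
25 | methyl (2Z)-3-iodo-2-{(E)-2-[(1S,4S,6R)-4-hydroxy-2,2,6-trimethyl-7-oxabicyclo[4.1.0]heptan-1-yl]ethenyl}prop-2-enoate | I/C=C(/C=C/[C@@]12O[C@]1(C)C[C@@H](O)CC2(C)C)C(=O)OC | intermediate
26 | (2Z)-3-iodo-2-{(E)-2-[(1S,4S,6R)-4-hydroxy-2,2,6-trimethyl-7-oxabicyclo[4.1.0]heptan-1-yl]ethenyl}prop-2-enoic acid | I/C=C(/C=C/[C@@]34O[C@]3(C)C[C@@H](O)CC4(C)C)C(=O)O | intermediate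
27 | (2Z)-2-en-4-ynoic acid from C–C coupling of 15 and 26 (C3 of the acrylic acid carries the polyenynyl chain, carboxyl cis to the alkyne) | CC1=C(C#C/C(C)=C/C=C/C=C/C=C(C)/C#C/C=C(/C=C/[C@@]34O[C@]3(C)C[C@@H](O)CC4(C)C)C(=O)O)C(C)(C)C[C@H](O)C1 | intermediate
28 | (5Z)-3-{(E)-2-[(1S,4S,6R)-4-hydroxy-2,2,6-trimethyl-7-oxabicyclo[4.1.0]heptan-1-yl]ethenyl}-5-{(2E,4E,6E,8E)-11-[(4R)-4-hydroxy-2,6,6-trimethylcyclohex-1-en-1-yl]-2,9-dimethylundeca-2,4,6,8-tetraen-10-yn-1-ylidene}furan-2(5H)-one | CC1=C(C#C/C(C)=C/C=C/C=C/C=C(C)/C=C2C=C(/C=C/[C@@]34O[C@]3(C)C[C@@H](O)CC4(C)C)C(=O)O/2)C(C)(C)C[C@H](O)C1 | target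

Total step count: 23.
Longest linear sequence: 12 steps (1, 2, 3, 4, 13, 14, 15, 16, 20, 21, 22, 23).

Steps most likely to fail

Step 23. While coupling and ring closure compete in one flask, oxidative homocoupling of the terminal alkyne, partial 6-endo closure to the 2-pyranone, or slow degradation of the polyene may lower the yield. The fallback separates the two events and sets out from 15 and 25. Sonogashira coupling of 15 with the methyl ester 25 (Pd(PPh3)4, CuI, Et3N) should give the methyl (Z)-enynoate F1, which cannot cyclise. Mild LiOH hydrolysis then gives the enynoic acid 27, where the route is rejoined. Catalytic AgNO3 in MeCN–THF at room temperature, a known silver-catalysed 5-exo-dig lactonisation of (Z)-2-en-4-ynoic acids, should then close 27 to 28.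

Step 20. The metalated phosphonate may be consumed by addition–elimination at the β-iodoacrylate of a second molecule faster than it adds to the neopentyl-type aldehyde. The fallback is a Julia–Kocienski olefination and sets out from 22 and 19. Bromide 22 with 2-mercaptobenzothiazole and Et3N should give the benzothiazolyl sulfide F2. Oxidation with H2O2 and catalytic ammonium molybdate should give the benzothiazolyl sulfone F3. NaHMDS is then added at −78 °C to a mixture of F3 and 19, so the anion is trapped as it forms, and the E diene 24 is reached, where the route is rejoined.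

Step 7. E selectivity may erode in the chromium-mediated iodo-olefination of the conjugated enynal, and the dienyl iodide may isomerise. The fallback sets out from 8. Colvin homologation with lithiated trimethylsilyldiazomethane (THF, −78 to 0 °C) should give the terminal enediyne F4. Hydrozirconation of its terminal alkyne with Cp2Zr(H)Cl followed by iodine fixes the E geometry by syn addition and returns to the route at 9.

Further compounds
F1 | step 23 | methyl ester of enynoic acid 27 | CC1=C(C#C/C(C)=C/C=C/C=C/C=C(C)/C#C/C=C(/C=C/[C@@]34O[C@]3(C)C[C@@H](O)CC4(C)C)C(=O)OC)C(C)(C)C[C@H](O)C1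
F2 | step 20 | methyl (2E)-2-[(1,3-benzothiazol-2-ylsulfanyl)methyl]-3-iodoprop-2-enoate | I/C=C(/CSc1nc2ccccc2s1)C(=O)OC
F3 | step 20 | methyl (2E)-2-[(1,3-benzothiazol-2-ylsulfonyl)methyl]-3-iodoprop-2-enoate | I/C=C(/CS(=O)(=O)c1nc2ccccc2s1)C(=O)OC
F4 | step 7 | tert-butyl{[(1R)-3,5,5-trimethyl-4-[(3E)-3-methylhex-3-ene-1,5-diyn-1-yl]cyclohex-3-en-1-yl]oxy}dimethylsilane | CC1=C(C#C/C(C)=C/C#C)C(C)(C)C[C@H](O[Si](C)(C)C(C)(C)C)C1
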